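**Retrosynthetic overview**
- The target comes from peracid epoxidation of the 1(10)-olefin of a macrocyclic diester. Its C8 ester comes from Mitsunobu inversion of an 8α-alcohol with (2S,3S)-epoxyangelic acid.
- Key disconnection C7–C8: intramolecular Nozaki–Hiyama allylation of a 3-(bromomethyl)butenolide onto a C8 aldehyde. The allylchromium is a lactone β-carbanion (homoenolate equivalent). This step closes the ten-membered ring, sets C7 and C8, and unveils the α-methylene lactone.
- The seco-precursor comes from an asymmetric nickel/chromium coupling at C3–C4 between a (Z)-iodoalkenyl butenolide and a β,γ-unsaturated aldehyde, followed by isovalerylation.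
- The butenolide comes from acrylate ring-closing metathesis of an (S)-iododienol (CBS reduction; hydroalumination/iodination fixes 4Z). The aldehyde comes from Zr-catalysed carboalumination and oxirane opening (fixes 1(10)E). The acid comes from Sharpless epoxidation of angelyl alcohol.
- Ring order: butenolide (lactone) ring first, ten-membered carbocycle second, oxirane last.

Assumption: germacranolide numbering (C1–C10 ring, C11–C13 lactone, C14/C15 methyls) is used throughout; in this frame the target is the 1β,10α-epoxy-3β-isovaleryloxy-8β-epoxyangeloyloxy-4Z-germacranolide with H-7α (1R,3S,6R,7R,8R,10R,2'S,3'S). TBS = tert-butyldimethylsilyl.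

**Route**

Step 1
Reactants: 1 (E)-but-2-enoyl chloride; 2 propyne
Product: 3 (E)-hept-2-en-5-yn-4-one
Conditions: PdCl2(PPh3)2 (2 mol %), CuI (4 mol %), Et3N (1.1 equiv), THF, 0 °C to rt
Reagents that add atoms: none
Why: Acyl Sonogashira coupling: the copper acetylide of propyne transmetalates to the acylpalladium from 1 and reductive elimination gives the ynone; the E-olefin is untouched and no stereocentre is formed.

Step 2
Reactants: 3 (E)-hept-2-en-5-yn-4-one
Product: 4 (S,E)-hept-2-en-5-yn-4-ol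
Conditions: (S)-Me-CBS (20 mol %), catecholborane (1.5 equiv), toluene/CH2Cl2, −78 °C
Reagents that add atoms: none
Why: Corey–Bakshi–Shibata reduction: the ketone binds the oxazaborolidine–borane with the propenyl group as the large and the linear propynyl group as the small substituent, so hydride delivery gives the 4S carbinol (the future C6), and 1,2-reduction is favoured at low temperature.

Step 3
Reactants: 4 (S,E)-hept-2-en-5-yn-4-ol
Product: 6 (2E,4S,5Z)-6-iodohepta-2,5-dien-4-ol, via cyclic alkenylalanate 5 (not isolated)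
Conditions: NaAlH2(OCH2CH2OMe)2 (1.6 equiv), THF, 0 °C to rt; EtOAc; then I2, −78 °C
Reagents that add atoms: iodine, II
Why: Alkoxide-directed trans-hydroalumination of the propargylic alcohol puts aluminium on the distal alkyne carbon (five-membered alanate 5) and iodinolysis goes with retention, so iodine ends up cis to the carbinol carbon (Z), which later fixes the 4Z ring geometry; the allylic E-olefin is not reduced.

Step 4
Reactants: 7 ethyl 2-(hydroxymethyl)prop-2-enoate
Product: 8 ethyl 2-{[(TBS)oxy]methyl}prop-2-enoate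
Conditions: TBSCl, imidazole, DMF, 0 °C to rt
Reagents that add atoms: tert-butyldimethylsilyl chloride, CC(C)(C)[Si](C)(C)Cl
Why: Standard imidazole-mediated silylation of the primary allylic alcohol; it masks the future allylic bromide position during the later nickel/chromium coupling.

Step 5
Reactants: 8 ethyl 2-{[(TBS)oxy]methyl}prop-2-enoate
Product: 9 2-{[(TBS)oxy]methyl}prop-2-enoic acid
Conditions: LiOH, THF/H2O, 0 °C to rt; then 1 M HCl to pH 3
Reagents that add atoms: lithium hydroxide, [Li+].[OH-]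
Why: Saponification (acyl–oxygen cleavage) of the ethyl ester; the primary silyl ether survives cold aqueous LiOH.

Step 6
Reactants: 6 (2E,4S,5Z)-6-iodohepta-2,5-dien-4-ol; 9 2-{[(TBS)oxy]methyl}prop-2-enoic acid
Product: 10 (2E,4S,5Z)-6-iodohepta-2,5-dien-4-yl 2-{[(TBS)oxy]methyl}prop-2-enoate
Conditions: DCC, DMAP (10 mol %), CH2Cl2, 0 °C to rt
Reagents that add atoms: none
Why: Steglich esterification acylates the secondary alcohol without breaking its C–O bond, so the stereocentre is retained.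

Step 7
Reactants: 10 (2E,4S,5Z)-6-iodohepta-2,5-dien-4-yl 2-{[(TBS)oxy]methyl}prop-2-enoate
Product: 11 (S)-3-{[(TBS)oxy]methyl}-5-[(Z)-2-iodoprop-1-en-1-yl]furan-2(5H)-one
Conditions: second-generation Hoveyda–Grubbs catalyst (5 mol %), toluene, 80 °C, argon sparge
Reagents that add atoms: none
Why: Ring-closing metathesis: the ruthenium carbene loads on the propenyl group and closes onto the 1,1-disubstituted acrylate to the butenolide with loss of propene; the trisubstituted iodoalkene is inert and the stereocentre is untouched.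

Step 8
Reactants: 12 tert-butyl(but-3-yn-1-yloxy)dimethylsilane; 13 oxirane
Product: 16 (E)-6-[(TBS)oxy]-4-methylhex-3-en-1-ol, via alkenyldimethylalane 14 (not isolated), via lithium alkenylalanate 15 (not isolated)
Conditions: Me3Al (2 equiv), Cp2ZrCl2 (20 mol %), CH2Cl2, 0 °C to rt; then n-BuLi, THF/hexane, −78 °C; oxirane, −78 to 0 °C; aqueous work-up
Reagents that add atoms: trimethylaluminium, C[Al](C)C
Why: Negishi zirconium-catalysed syn-carboalumination adds Me and Al cis across the alkyne (E-alkenylalane 14, methyl on the internal carbon), and the ate complex 15 opens oxirane with retention of alkene geometry to give the E-trisubstituted homoallylic alcohol.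

Step 9
Reactants: 16 (E)-6-[(TBS)oxy]-4-methylhex-3-en-1-ol
Product: 17 (E)-6-[(TBS)oxy]-4-methylhex-3-enal
Conditions: DMP, CH2Cl2, 0 °C to rt; used crude
Reagents that add atoms: none
Why: Dess–Martin oxidation under neutral conditions gives the β,γ-unsaturated aldehyde without migration of the double bond.

Step 10
Reactants: 11 (S)-3-{[(TBS)oxy]methyl}-5-[(Z)-2-iodoprop-1-en-1-yl]furan-2(5H)-one; 17 (E)-6-[(TBS)oxy]-4-methylhex-3-enal
Product: 18 (R)-3-{[(TBS)oxy]methyl}-5-[(1Z,3S,5E)-8-[(TBS)oxy]-3-hydroxy-2,6-dimethylocta-1,5-dien-1-yl]furan-2(5H)-one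
Conditions: CrCl2 (4 equiv), NiCl2 (2 mol %), Kishi-type chiral oxazoline–sulfonamide ligand (4.4 equiv, the enantiomer that directs Re-face attack), Et3N (4.4 equiv), THF, rt
Reagents that add atoms: none
Why: Asymmetric Nozaki–Hiyama–Kishi coupling: zerovalent nickel activates the alkenyl iodide, transmetalation gives an alkenylchromium that keeps the Z geometry and adds to the aldehyde, the chiral sulfonamide on chromium directing Re-face attack to set 3S; lactone, silyl ethers and the enolisable aldehyde tolerate the neutral conditions.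

Step 11
Reactants: 18 (R)-3-{[(TBS)oxy]methyl}-5-[(1Z,3S,5E)-8-[(TBS)oxy]-3-hydroxy-2,6-dimethylocta-1,5-dien-1-yl]furan-2(5H)-one; 19 3-methylbutanoic anhydride
Product: 20 (1Z,3S,5E)-8-[(TBS)oxy]-1-[(R)-4-{[(TBS)oxy]methyl}-5-oxo-2,5-dihydrofuran-2-yl]-2,6-dimethylocta-1,5-dien-3-yl 3-methylbutanoate
Conditions: DMAP (10 mol %), pyridine, CH2Cl2, 0 °C
Reagents that add atoms: none
Why: DMAP-catalysed acylation installs the isovalerate of the target on the C3 alcohol with retention; the weak base at 0 °C avoids deprotonation at the butenolide γ-position.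

Step 12
Reactants: 20 (1Z,3S,5E)-8-[(TBS)oxy]-1-[(R)-4-{[(TBS)oxy]methyl}-5-oxo-2,5-dihydrofuran-2-yl]-2,6-dimethylocta-1,5-dien-3-yl 3-methylbutanoate
Product: 21 (1Z,3S,5E)-8-hydroxy-1-[(R)-4-(hydroxymethyl)-5-oxo-2,5-dihydrofuran-2-yl]-2,6-dimethylocta-1,5-dien-3-yl 3-methylbutanoate
Conditions: HF·pyridine, THF/pyridine, 0 °C to rt
Reagents that add atoms: none
Why: Fluoride cleaves both primary silyl ethers; esters, lactone and olefins are inert to buffered HF·pyridine.

Step 13
Reactants: 21 (1Z,3S,5E)-8-hydroxy-1-[(R)-4-(hydroxymethyl)-5-oxo-2,5-dihydrofuran-2-yl]-2,6-dimethylocta-1,5-dien-3-yl 3-methylbutanoate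
Product: 22 (1Z,3S,5E)-1-[(R)-4-(bromomethyl)-5-oxo-2,5-dihydrofuran-2-yl]-8-hydroxy-2,6-dimethylocta-1,5-dien-3-yl 3-methylbutanoate
Conditions: NBS (1.3 equiv), Me2S (1.5 equiv), CH2Cl2, −20 to 0 °C
Reagents that add atoms: N-bromosuccinimide, O=C1CCC(=O)N1Br
Why: Corey–Kim halogenation: the sulfonium reagent from NBS and Me2S converts only the allylic alcohol into the bromide by SN2 collapse of its alkoxysulfonium salt, while the saturated primary alcohol is returned on work-up.

Step 14
Reactants: 22 (1Z,3S,5E)-1-[(R)-4-(bromomethyl)-5-oxo-2,5-dihydrofuran-2-yl]-8-hydroxy-2,6-dimethylocta-1,5-dien-3-yl 3-methylbutanoate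
Product: 23 (1Z,3S,5E)-1-[(R)-4-(bromomethyl)-5-oxo-2,5-dihydrofuran-2-yl]-2,6-dimethyl-8-oxoocta-1,5-dien-3-yl 3-methylbutanoate
Conditions: DMP, CH2Cl2, 0 °C; used at once
Reagents that add atoms: none
Why: Dess–Martin oxidation of the remaining primary alcohol gives the β,γ-unsaturated C8 aldehyde under neutral conditions that leave the allylic bromide alone.

Step 15
Reactants: 23 (1Z,3S,5E)-1-[(R)-4-(bromomethyl)-5-oxo-2,5-dihydrofuran-2-yl]-2,6-dimethyl-8-oxoocta-1,5-dien-3-yl 3-methylbutanoate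
Product: 25 (3S,6R,7R,8S)-8-hydroxy-3-[(3-methylbutanoyl)oxy]germacra-1(10)E,4Z,11(13)-trien-12,6-olide, via allylchromium dichloride 24 (not isolated)
Conditions: CrCl2 (8 equiv), THF, 2 mM, syringe-pump addition over 12 h, rt
Reagents that add atoms: none
Why: Proposed new method: CrCl2 inserts into the allylic C–Br bond to give allylchromium 24, in which the butenolide β-carbon C7 (normally an acceptor) is the nucleophilic γ-terminus, a lactone homoenolate equivalent, and adds to the C8 aldehyde carbon through a six-membered chair transition state (Nozaki–Hiyama allylation; closest known types are intermolecular Cr- or Zn-mediated additions of 3-(bromomethyl)furan-2(5H)-ones to aldehydes and Cr-mediated ten-membered closures of 2-(bromomethyl)acrylates); attack anti to the C6 alkenyl arm gives the 6,7-trans lactone (7R), the chair with the C9 tether equatorial gives the 7,8-anti carbinol (8S, 8α-OH), and the allyl transposition regenerates the exocyclic methylene.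

Step 16
Reactants: 26 (Z)-2-methylbut-2-enoic acid (angelic acid)
Product: 27 (Z)-2-methylbut-2-en-1-ol
Conditions: LiAlH4, Et2O, 0 °C
Reagents that add atoms: none
Why: Hydride reduction of the acid to the allylic alcohol; the Z geometry is kept because neither conjugate addition nor enolisation occurs.

Step 17
Reactants: 27 (Z)-2-methylbut-2-en-1-ol
Product: 28 [(2R,3S)-2,3-dimethyloxiran-2-yl]methanol
Conditions: Ti(OiPr)4 (20 mol %), D-(−)-diethyl tartrate (24 mol %), t-BuOOH, 4 Å MS, CH2Cl2, −20 °C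
Reagents that add atoms: tert-butyl hydroperoxide, CC(C)(C)OO
Why: Sharpless asymmetric epoxidation: the D-(−)-tartrate catalyst delivers oxygen to the olefin face opposite to that used by the L-(+) ligand, giving the (2R,3S) epoxy alcohol, and the cis relationship of CH2OH and the C3 methyl comes from the Z olefin.

Step 18
Reactants: 28 [(2R,3S)-2,3-dimethyloxiran-2-yl]methanol
Product: 29 (2S,3S)-2,3-dimethyloxirane-2-carboxylic acid
Conditions: RuCl3 (2 mol %), NaIO4 (4 equiv), MeCN/CCl4/H2O, rt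
Reagents that add atoms: water, O
Why: RuO4 generated in situ oxidises the primary alcohol via the aldehyde hydrate to the acid without opening the trisubstituted epoxide; C2 keeps its spatial arrangement (the descriptor changes to S only through the priority change).

Step 19
Reactants: 25 (3S,6R,7R,8S)-8-hydroxy-3-[(3-methylbutanoyl)oxy]germacra-1(10)E,4Z,11(13)-trien-12,6-olide; 29 (2S,3S)-2,3-dimethyloxirane-2-carboxylic acid
Product: 30 (3S,6R,7R,8R)-8-{[(2S,3S)-2,3-dimethyloxirane-2-carbonyl]oxy}-3-[(3-methylbutanoyl)oxy]germacra-1(10)E,4Z,11(13)-trien-12,6-olide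
Conditions: PPh3 (2 equiv), DIAD (2 equiv), toluene, 0 °C to rt
Reagents that add atoms: none
Why: Mitsunobu esterification: SN2 displacement of the C8 alkoxyphosphonium by the carboxylate of 29 inverts C8 (8S to 8R, 8β-ester); the epoxy acid is acidic enough and its two stereocentres are not involved.

Step 20
Reactants: 30 (3S,6R,7R,8R)-8-{[(2S,3S)-2,3-dimethyloxirane-2-carbonyl]oxy}-3-[(3-methylbutanoyl)oxy]germacra-1(10)E,4Z,11(13)-trien-12,6-olide
Product: 31 (1R,3S,6R,7R,8R,10R)-1,10-epoxy-8-{[(2S,3S)-2,3-dimethyloxirane-2-carbonyl]oxy}-3-[(3-methylbutanoyl)oxy]germacra-4Z,11(13)-dien-12,6-olide (CNP0167461.1)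
Conditions: mCPBA (1.1 equiv), CH2Cl2, 0 °C
Reagents that add atoms: 3-chloroperbenzoic acid, O=C(OO)c1cccc(Cl)c1
Why: Prilezhaev epoxidation: the 1(10)-olefin is the only electron-rich alkene (C4=C5 is flanked by two allylic acyloxy groups, the methylene is conjugated), and in the germacranolide ring it stands roughly perpendicular to the ring plane, so the peracid attacks its outer face to give the 1β,10α (1R,10R) epoxide from the E-olefin.

**Compound list**

1 | (E)-but-2-enoyl chloride | C/C=C/C(Cl)=O | starting material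
2 | propyne | CC#C | starting material
3 | (E)-hept-2-en-5-yn-4-one | C/C=C/C(=O)C#CC | intermediate
4 | (S,E)-hept-2-en-5-yn-4-ol | C/C=C/[C@H](O)C#CC | intermediate
5 | sodium (5S)-2,2-bis(2-methoxyethoxy)-3-methyl-5-[(E)-prop-1-en-1-yl]-2,5-dihydro-1,2-oxaaluminol-2-uide (cyclic alkenylalanate) | C/C=C/[C@@H]1O[Al-](OCCOC)(OCCOC)C(C)=C1.[Na+] | intermediate (not isolated)
6 | (2E,4S,5Z)-6-iodohepta-2,5-dien-4-ol | C/C=C/[C@H](O)/C=C(/C)I | intermediate
7 | ethyl 2-(hydroxymethyl)prop-2-enoate | C=C(CO)C(=O)OCC | starting material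
8 | ethyl 2-{[(tert-butyldimethylsilyl)oxy]methyl}prop-2-enoate | C=C(CO[Si](C)(C)C(C)(C)C)C(=O)OCC | intermediate
9 | 2-{[(tert-butyldimethylsilyl)oxy]methyl}prop-2-enoic acid | C=C(CO[Si](C)(C)C(C)(C)C)C(=O)O | intermediate
10 | (2E,4S,5Z)-6-iodohepta-2,5-dien-4-yl 2-{[(tert-butyldimethylsilyl)oxy]methyl}prop-2-enoate | C/C=C/[C@H](OC(=O)C(=C)CO[Si](C)(C)C(C)(C)C)/C=C(/C)I | intermediate
11 | (S)-3-{[(tert-butyldimethylsilyl)oxy]methyl}-5-[(Z)-2-iodoprop-1-en-1-yl]furan-2(5H)-one | O=C1O[C@H](/C=C(/C)I)C=C1CO[Si](C)(C)C(C)(C)C | intermediate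
12 | tert-butyl(but-3-yn-1-yloxy)dimethylsilane | C#CCCO[Si](C)(C)C(C)(C)C | starting material
13 | oxirane | C1CO1 | starting material
14 | (E)-{4-[(tert-butyldimethylsilyl)oxy]-2-methylbut-1-en-1-yl}dimethylalane | C[Al](C)/C=C(\C)CCO[Si](C)(C)C(C)(C)C | intermediate (not isolated)
15 | lithium butyl{(E)-4-[(tert-butyldimethylsilyl)oxy]-2-methylbut-1-en-1-yl}dimethylalanate | [Li+].CCCC[Al-](C)(C)/C=C(\C)CCO[Si](C)(C)C(C)(C)C | intermediate (not isolated)
16 | (E)-6-[(tert-butyldimethylsilyl)oxy]-4-methylhex-3-en-1-ol | OCC/C=C(\C)CCO[Si](C)(C)C(C)(C)C | intermediate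
17 | (E)-6-[(tert-butyldimethylsilyl)oxy]-4-methylhex-3-enal | O=CC/C=C(\C)CCO[Si](C)(C)C(C)(C)C | intermediate
18 | (R)-3-{[(tert-butyldimethylsilyl)oxy]methyl}-5-[(1Z,3S,5E)-8-[(tert-butyldimethylsilyl)oxy]-3-hydroxy-2,6-dimethylocta-1,5-dien-1-yl]furan-2(5H)-one | O=C1O[C@H](/C=C(/C)[C@@H](O)C/C=C(\C)CCO[Si](C)(C)C(C)(C)C)C=C1CO[Si](C)(C)C(C)(C)C | intermediate
19 | 3-methylbutanoic anhydride (isovaleric anhydride) | CC(C)CC(=O)OC(=O)CC(C)C | starting material
20 | (1Z,3S,5E)-8-[(tert-butyldimethylsilyl)oxy]-1-[(R)-4-{[(tert-butyldimethylsilyl)oxy]methyl}-5-oxo-2,5-dihydrofuran-2-yl]-2,6-dimethylocta-1,5-dien-3-yl 3-methylbutanoate | O=C1O[C@H](/C=C(/C)[C@@H](OC(=O)CC(C)C)C/C=C(\C)CCO[Si](C)(C)C(C)(C)C)C=C1CO[Si](C)(C)C(C)(C)C | intermediate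
21 | (1Z,3S,5E)-8-hydroxy-1-[(R)-4-(hydroxymethyl)-5-oxo-2,5-dihydrofuran-2-yl]-2,6-dimethylocta-1,5-dien-3-yl 3-methylbutanoate | O=C1O[C@H](/C=C(/C)[C@@H](OC(=O)CC(C)C)C/C=C(\C)CCO)C=C1CO | intermediate
22 | (1Z,3S,5E)-1-[(R)-4-(bromomethyl)-5-oxo-2,5-dihydrofuran-2-yl]-8-hydroxy-2,6-dimethylocta-1,5-dien-3-yl 3-methylbutanoate | O=C1O[C@H](/C=C(/C)[C@@H](OC(=O)CC(C)C)C/C=C(\C)CCO)C=C1CBr | intermediate
23 | (1Z,3S,5E)-1-[(R)-4-(bromomethyl)-5-oxo-2,5-dihydrofuran-2-yl]-2,6-dimethyl-8-oxoocta-1,5-dien-3-yl 3-methylbutanoate | O=C1O[C@H](/C=C(/C)[C@@H](OC(=O)CC(C)C)C/C=C(\C)CC=O)C=C1CBr | intermediate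
24 | {[(R)-5-{(1Z,3S,5E)-2,6-dimethyl-3-[(3-methylbutanoyl)oxy]-8-oxoocta-1,5-dien-1-yl}-2-oxo-2,5-dihydrofuran-3-yl]methyl}chromium dichloride (trivalent chromium σ-allyl) | O=C1O[C@H](/C=C(/C)[C@@H](OC(=O)CC(C)C)C/C=C(\C)CC=O)C=C1C[Cr](Cl)Cl | intermediate (not isolated)
25 | (3S,6R,7R,8S)-8-hydroxy-3-[(3-methylbutanoyl)oxy]germacra-1(10)E,4Z,11(13)-trien-12,6-olide (8α-OH, 3β-ester, H-6β, H-7α) | C=C1C(=O)O[C@@H]2/C=C(/C)[C@@H](OC(=O)CC(C)C)C/C=C(\C)C[C@H](O)[C@@H]12 | intermediate
26 | (Z)-2-methylbut-2-enoic acid (angelic acid) | C/C=C(/C)C(=O)O | starting material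
27 | (Z)-2-methylbut-2-en-1-ol | C/C=C(/C)CO | intermediate
28 | [(2R,3S)-2,3-dimethyloxiran-2-yl]methanol | OC[C@@]1(C)O[C@H]1C | intermediate
29 | (2S,3S)-2,3-dimethyloxirane-2-carboxylic acid | OC(=O)[C@@]1(C)O[C@H]1C | intermediate
30 | (3S,6R,7R,8R)-8-{[(2S,3S)-2,3-dimethyloxirane-2-carbonyl]oxy}-3-[(3-methylbutanoyl)oxy]germacra-1(10)E,4Z,11(13)-trien-12,6-olide | C=C1C(=O)O[C@@H]2/C=C(/C)[C@@H](OC(=O)CC(C)C)C/C=C(\C)C[C@@H](OC(=O)[C@@]3(C)O[C@H]3C)[C@@H]12 | intermediate
31 | (1R,3S,6R,7R,8R,10R)-1,10-epoxy-8-{[(2S,3S)-2,3-dimethyloxirane-2-carbonyl]oxy}-3-[(3-methylbutanoyl)oxy]germacra-4Z,11(13)-dien-12,6-olide (CNP0167461.1) | C=C1C(=O)O[C@@H]2/C=C(/C)[C@@H](OC(=O)CC(C)C)C[C@H]3O[C@]3(C)C[C@@H](OC(=O)[C@@]3(C)O[C@H]3C)[C@@H]12 | target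

**Step count and risks**

Total steps: 20. Longest linear sequence: 13 (steps 1, 2, 3, 6, 7, 10, 11, 12, 13, 14, 15, 19, 20).

Most likely to fail, in this order:

1. Step 15 (ten-membered closure). Ring strain, cis/trans lactone fusion and the C8 configuration are all decided in one untested transition state, and the chromium alkoxide could translactonise to the 8,12-olide. The fallback makes the C7–C8 bond in the open chain and closes the ring at C3–C4 instead; it sets out from 11 and 17 and returns at 30.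
 - Ph3PBr2 (CH2Cl2, 0 °C) turns the silyl ether of 11 directly into (S)-3-(bromomethyl)-5-[(Z)-2-iodoprop-1-en-1-yl]furan-2(5H)-one F1.
 - HC(OMe)3, CSA, MeOH converts 17 in one pot (acetal formation and loss of the silyl group) into (E)-6,6-dimethoxy-3-methylhex-3-en-1-ol F2, and DMP gives (E)-6,6-dimethoxy-3-methylhex-3-enal F3.
 - CrCl2 (THF, rt, no nickel, so the iodoalkene survives) couples F1 with F3 to the 7,8-anti seco-lactone alcohol F4 (attack anti to the C6 arm, chair transition state).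
 - Mitsunobu reaction of F4 with 29 gives the 8β seco-ester acetal F5, and PPTS in wet acetone frees the seco-aldehyde F6.
 - An intramolecular asymmetric NiCl2/CrCl2 coupling (ligand of step 10, high dilution) closes the ring to the macrocyclic 3β-alcohol F7, and acylation with 19 gives 30.

2. Step 19 (Mitsunobu inversion of a hindered macrocyclic alcohol next to the lactone; elimination or translactonisation may compete). The fallback is oxidation and reduction followed by a retentive esterification; it sets out from 25 and returns at 30.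
 - DMP gives the 8-ketone F8.
 - NaBH4, CeCl3·7H2O, MeOH, −78 °C reduces it from the α-face, anti to the C7–C11 bond, to the 8β-alcohol F9; the cerium salt suppresses conjugate reduction of the methylene lactone.
 - Yamaguchi esterification with 29 (2,4,6-trichlorobenzoyl chloride, Et3N, DMAP, toluene) gives 30.
 - If step 15 itself delivers F9, only this esterification is needed.

3. Step 10 (reagent-controlled C3 configuration with a hindered trisubstituted iodoalkene and an enolisable aldehyde). The fallback sets C3 by ketone reduction; it sets out from 11 and 17 and returns at 18.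
 - Ligand-free CrCl2/NiCl2 (cat.) coupling in DMSO gives the C3-epimer mixture F10.
 - DMP gives the Z-enone F11.
 - (R)-Me-CBS with catecholborane at −78 °C gives 18 by reagent-controlled 1,2-reduction.

**Further compounds**

F1 | step 15 | (S)-3-(bromomethyl)-5-[(Z)-2-iodoprop-1-en-1-yl]furan-2(5H)-one | O=C1O[C@H](/C=C(/C)I)C=C1CBr
F2 | step 15 | (E)-6,6-dimethoxy-3-methylhex-3-en-1-ol | OCC/C(C)=C/CC(OC)OC
F3 | step 15 | (E)-6,6-dimethoxy-3-methylhex-3-enal | O=CC/C(C)=C/CC(OC)OC
F4 | step 15 | 7,8-anti seco-lactone alcohol: 4-[(E)-1-hydroxy-6,6-dimethoxy-3-methylhex-3-en-1-yl]-5-[(Z)-2-iodoprop-1-en-1-yl]-3-methylideneoxolan-2-one (6,7-trans, 8α-OH) | C=C1C(=O)O[C@H](/C=C(/C)I)[C@H]1[C@@H](O)C/C(C)=C/CC(OC)OC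
F5 | step 15 | 8β seco-ester acetal: (2S,3S)-2,3-dimethyloxirane-2-carboxylate of C8-inverted F4 | C=C1C(=O)O[C@H](/C=C(/C)I)[C@H]1[C@H](OC(=O)[C@@]2(C)O[C@H]2C)C/C(C)=C/CC(OC)OC
F6 | step 15 | seco-aldehyde: F5 with the dimethyl acetal hydrolysed to the C3 aldehyde | C=C1C(=O)O[C@H](/C=C(/C)I)[C@H]1[C@H](OC(=O)[C@@]2(C)O[C@H]2C)C/C(C)=C/CC=O
F7 | step 15 | macrocyclic 3β-alcohol: (3S,6R,7R,8R)-8-{[(2S,3S)-2,3-dimethyloxirane-2-carbonyl]oxy}-3-hydroxygermacra-1(10)E,4Z,11(13)-trien-12,6-olide | C=C1C(=O)O[C@@H]2/C=C(/C)[C@@H](O)C/C=C(\C)C[C@@H](OC(=O)[C@@]3(C)O[C@H]3C)[C@@H]12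
F8 | step 19 | 8-ketone: (3S,6R,7S)-3-[(3-methylbutanoyl)oxy]-8-oxogermacra-1(10)E,4Z,11(13)-trien-12,6-olide | C=C1C(=O)O[C@@H]2/C=C(/C)[C@@H](OC(=O)CC(C)C)C/C=C(\C)CC(=O)[C@@H]12
F9 | step 19 | 8β-alcohol: (3S,6R,7R,8R)-8-hydroxy-3-[(3-methylbutanoyl)oxy]germacra-1(10)E,4Z,11(13)-trien-12,6-olide | C=C1C(=O)O[C@@H]2/C=C(/C)[C@@H](OC(=O)CC(C)C)C/C=C(\C)C[C@@H](O)[C@@H]12
F10 | step 10 | C3-epimer mixture: 18 and its 3R epimer | O=C1O[C@H](/C=C(/C)C(O)C/C=C(\C)CCO[Si](C)(C)C(C)(C)C)C=C1CO[Si](C)(C)C(C)(C)C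
F11 | step 10 | Z-enone: (R)-3-{[(tert-butyldimethylsilyl)oxy]methyl}-5-[(1Z,5E)-8-[(tert-butyldimethylsilyl)oxy]-2,6-dimethyl-3-oxoocta-1,5-dien-1-yl]furan-2(5H)-one | O=C1O[C@H](/C=C(/C)C(=O)C/C=C(\C)CCO[Si](C)(C)C(C)(C)C)C=C1CO[Si](C)(C)C(C)(C)C
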